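The plan cuts ring C at C3–C4 and O1–C2 and carries C2–C3(O)–C4, a 2-oxygenated 1,3-dicarbonyl, as a 4-benzyloxyisoxazole. C4 is bonded to C4a of ring A, whose neighbours C5 and C8a both bear oxygen. The derived nitrile oxide is therefore flanked on both sides, resists dimerisation and can be isolated. Its 1,3-dipolar cycloaddition to the preformed pyrrolidine enamine of the ring B benzyloxymethyl ketone makes C3–C4 and the isoxazole O–C2 bond in one operation and delivers C3 already oxygenated. The precursors are 2,4,6-tris(methoxymethoxy)-3,5-dimethylbenzonitrile oxide and the tribenzylated ketone. Reductive N–O cleavage, acid and hydrogenolysis then give the flavonol.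

Key step: step 10

Remarks on the chemistry
- Ring A carries MOM instead of benzyl ethers. MOMCl alkylates phloroglucinol on oxygen, the OMOM groups direct all three ring metalations, and they crowd the dipole less. They also leave in the acid step that closes ring C while O3 stays benzylated, so no free, air-sensitive 2-hydroxy-1,3-dicarbonyl is exposed.
- Ring B comes from a 4-O-methylgallate and not from 2-methoxyresorcinol. Halogenation or lithiation of 2-methoxyresorcinol or its ethers goes to C4, next to a flanking oxygen, and not to C5 para to the methoxy group.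
- The enamine is made beforehand and freed of pyrrolidine, because secondary amines add to nitrile oxides to give amidoximes.
- Assumption: methyl 3,5-dihydroxy-4-methoxybenzoate and tributyl[(benzyloxy)methyl]stannane are catalogue compounds. The target has no stereocentre.

Step 1
Reactants: 1 phloroglucinol
Product: 2 1,3,5-tris(methoxymethoxy)benzene
Conditions: NaH, MOMCl, DMF, 0 °C to rt
Reagents that add atoms: chloromethyl methyl ether (MOMCl), COCCl
Why: Williamson-type O-alkylation in which the hard, oxocarbenium-like electrophile should be taken up by the phenoxide oxygens rather than by the nucleophilic ring carbons, the usual weakness of phloroglucinol alkylations with softer halides.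

Step 2
Reactants: 2 1,3,5-tris(methoxymethoxy)benzene
Product: 4 1,3,5-tris(methoxymethoxy)-2-methylbenzene, via aryllithium 3 (not isolated)
Conditions: n-BuLi, TMEDA, THF, 0 °C; MeI, 0 °C to rt
Reagents that add atoms: iodomethane, CI
Why: Directed ortho-metalation followed by SN2 methylation, since every ring hydrogen of 2 lies between two chelating OMOM groups and one equivalent of base should therefore give 3 cleanly.

Step 3
Reactants: 4 1,3,5-tris(methoxymethoxy)-2-methylbenzene
Product: 6 1,3,5-tris(methoxymethoxy)-2,4-dimethylbenzene, via aryllithium 5 (not isolated)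
Conditions: n-BuLi, TMEDA, THF, 0 °C; MeI, 0 °C to rt
Reagents that add atoms: iodomethane, CI
Why: Second directed ortho-metalation, in which the two remaining ring hydrogens are equivalent and each still sits between two OMOM groups, so ring lithiation should be far faster than lateral deprotonation of the methyl group.

Step 4
Reactants: 6 1,3,5-tris(methoxymethoxy)-2,4-dimethylbenzene
Product: 8 2,4,6-tris(methoxymethoxy)-3,5-dimethylbenzaldehyde, via aryllithium 7 (not isolated)
Conditions: n-BuLi, TMEDA, THF, 0 °C; DMF, 0 °C to rt; aq NH4Cl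
Reagents that add atoms: N,N-dimethylformamide, CN(C)C=O
Why: Third directed ortho-metalation and formylation of the aryllithium with DMF (Bouveault aldehyde synthesis) at the only ring hydrogen left, the carbon that becomes C4a.

Step 5
Reactants: 8 2,4,6-tris(methoxymethoxy)-3,5-dimethylbenzaldehyde
Product: 9 (E)-2,4,6-tris(methoxymethoxy)-3,5-dimethylbenzaldehyde oxime
Conditions: NH2OH·HCl, NaOAc, EtOH/H2O, 60 °C
Reagents that add atoms: hydroxylamine hydrochloride, NO.Cl
Why: Oxime condensation under acetate buffer, mild enough for the acetal-type MOM ethers and feasible despite the two ortho substituents because hydroxylamine is small.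

Step 6
Reactants: 9 (E)-2,4,6-tris(methoxymethoxy)-3,5-dimethylbenzaldehyde oxime
Product: 11 2,4,6-tris(methoxymethoxy)-3,5-dimethylbenzonitrile oxide, via hydroximoyl chloride 10 (not isolated)
Conditions: aq NaOCl, CH2Cl2, 0 °C
Reagents that add atoms: none
Why: Oxidative dehydrogenation of an aldoxime by chlorination and base-induced loss of HCl, expected to be clean because the hexasubstituted ring has no site for nuclear chlorination and the two ortho OMOM groups keep the dipole from dimerising, so it should be isolable by extraction and crystallisation.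

Step 7
Reactants: 12 methyl 3,5-dihydroxy-4-methoxybenzoate
Product: 13 methyl 3,5-bis(benzyloxy)-4-methoxybenzoate
Conditions: BnBr, K2CO3, DMF, 60 °C
Reagents that add atoms: benzyl bromide, BrCc1ccccc1
Why: Williamson ether synthesis on the two equivalent phenols of a benzoate whose 3,4,5-oxygenation relative to the carbonyl carbon is already that of ring B.

Step 8
Reactants: 13 methyl 3,5-bis(benzyloxy)-4-methoxybenzoate
Product: 14 3,5-bis(benzyloxy)-N,4-dimethoxy-N-methylbenzamide
Conditions: MeNH(OMe)·HCl, i-PrMgCl, THF, −20 to 0 °C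
Reagents that add atoms: N,O-dimethylhydroxylamine hydrochloride, CNOC.Cl
Why: Aminolysis of the ester by the chloromagnesium amide of N,O-dimethylhydroxylamine should give the Weinreb amide directly and leave the aryl ethers untouched.

Step 9
Reactants: 14 3,5-bis(benzyloxy)-N,4-dimethoxy-N-methylbenzamide; 15 tributyl[(benzyloxy)methyl]stannane
Product: 17 2-(benzyloxy)-1-[3,5-bis(benzyloxy)-4-methoxyphenyl]ethanone, via benzyloxymethyllithium 16 (not isolated)
Conditions: 15, n-BuLi, THF, −78 °C; then 14, −78 to −40 °C; aq NH4Cl
Reagents that add atoms: none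
Why: Tin–lithium exchange gives the α-alkoxy organolithium 16, which is stable at −78 °C, and the Weinreb ketone synthesis stops its addition at the ketone stage, so C3 arrives with its oxygen already benzylated.

Step 10
Reactants: 11 2,4,6-tris(methoxymethoxy)-3,5-dimethylbenzonitrile oxide; 17 2-(benzyloxy)-1-[3,5-bis(benzyloxy)-4-methoxyphenyl]ethanone
Product: 20 4-(benzyloxy)-5-[3,5-bis(benzyloxy)-4-methoxyphenyl]-3-[2,4,6-tris(methoxymethoxy)-3,5-dimethylphenyl]isoxazole, via enamine 18 (not isolated), via aminoisoxazoline 19 (not isolated)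
Conditions: 17, pyrrolidine, TiCl4, PhMe, 0 °C to rt; filter under Ar, evaporate; 11, PhMe, rt to 50 °C; AcOH, 50 °C
Reagents that add atoms: none
Why: TiCl4 acts as Lewis acid and water scavenger to turn the aryl ketone, which can enolise only toward the CH2OBn carbon, into enamine 18, and the surplus amine is stripped first because it would otherwise consume the dipole as an amidoxime. Dipole 11 then adds across the enamine C=C in a concerted but strongly asynchronous 1,3-dipolar cycloaddition (enamine HOMO, dipole LUMO), the closest known reaction type being the nitrile oxide–enamine synthesis of 3,4,5-trisubstituted isoxazoles. The single new ring, the five-membered isoxazoline of 19, is closed by the [3+2] event itself, with C3–C4 and O–C2 (flavone numbering) formed together. The two stereocentres of 19 are transient and vanish when AcOH protonates the aminal nitrogen and pyrrolidine leaves together with the adjacent ring proton, so 20 is achiral and no stereocontrol is required. The step needs regioselectivity, and two factors favour the same orientation, which maps isoxazole C3 onto flavone C4 and isoxazole C5 onto flavone C2: nitrogen outweighs the benzyloxy oxygen as donor, so the CH(OBn) carbon is the nucleophilic end that meets the dipole carbon, and sterically the dipole oxygen goes to the fully substituted carbon. The step also needs the dipole to outlive a slow partner, which the two ortho OMOM groups, buttressed by the neighbouring methyl groups, secure by blocking furoxan formation.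

Step 11
Reactants: 20 4-(benzyloxy)-5-[3,5-bis(benzyloxy)-4-methoxyphenyl]-3-[2,4,6-tris(methoxymethoxy)-3,5-dimethylphenyl]isoxazole
Product: 21 (2E)-3-amino-2-(benzyloxy)-1-[3,5-bis(benzyloxy)-4-methoxyphenyl]-3-[2,4,6-tris(methoxymethoxy)-3,5-dimethylphenyl]prop-2-en-1-one
Conditions: Mo(CO)6, MeCN/H2O, reflux
Reagents that add atoms: none
Why: Reductive N–O cleavage of an isoxazole by zerovalent molybdenum with water as hydrogen source, a method that should spare benzyl and MOM ethers and stop at the N–H···O=C chelated vinylogous amide.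

Step 12
Reactants: 21 (2E)-3-amino-2-(benzyloxy)-1-[3,5-bis(benzyloxy)-4-methoxyphenyl]-3-[2,4,6-tris(methoxymethoxy)-3,5-dimethylphenyl]prop-2-en-1-one
Product: 23 3-(benzyloxy)-2-[3,5-bis(benzyloxy)-4-methoxyphenyl]-5,7-dihydroxy-6,8-dimethyl-4H-chromen-4-one, via trihydroxy diketone 22 (not isolated)
Conditions: aq HCl, MeOH, reflux, under Ar
Reagents that add atoms: water, O
Why: One acid treatment should bring about acetal cleavage of the MOM ethers, hydrolysis of the primary enaminone to the 1,3-diketone and cyclodehydration as in the last stage of a Baker–Venkataraman flavone synthesis, with only one chromone possible because both ortho hydroxyls of ring A are equivalent and with no methylene bridging because ring A has no free position.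

Step 13
Reactants: 23 3-(benzyloxy)-2-[3,5-bis(benzyloxy)-4-methoxyphenyl]-5,7-dihydroxy-6,8-dimethyl-4H-chromen-4-one
Product: 24 6,8-di-C-methylmyricetin 4'-methyl ether
Conditions: H2 (1 atm), Pd/C, THF/MeOH, rt
Reagents that add atoms: none
Why: Catalytic hydrogenolysis of the three benzyl ethers, the customary last step for flavonols, should leave the chromone double bond, the methyl ether and the C-methyl groups untouched.

Compound list
1 | phloroglucinol | Oc1cc(O)cc(O)c1 | starting material
2 | 1,3,5-tris(methoxymethoxy)benzene | COCOc1cc(OCOC)cc(OCOC)c1 | intermediate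
3 | 2,4,6-tris(methoxymethoxy)phenyllithium | [Li]c1c(OCOC)cc(OCOC)cc1OCOC | intermediate
4 | 1,3,5-tris(methoxymethoxy)-2-methylbenzene | COCOc1cc(OCOC)c(C)c(OCOC)c1 | intermediate
5 | 2,4,6-tris(methoxymethoxy)-3-methylphenyllithium | [Li]c1c(OCOC)cc(OCOC)c(C)c1OCOC | intermediate
6 | 1,3,5-tris(methoxymethoxy)-2,4-dimethylbenzene | Cc1c(OCOC)cc(OCOC)c(C)c1OCOC | intermediate
7 | 2,4,6-tris(methoxymethoxy)-3,5-dimethylphenyllithium | [Li]c1c(OCOC)c(C)c(OCOC)c(C)c1OCOC | intermediate
8 | 2,4,6-tris(methoxymethoxy)-3,5-dimethylbenzaldehyde | COCOc1c(C)c(OCOC)c(C)c(OCOC)c1C=O | intermediate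
9 | (E)-2,4,6-tris(methoxymethoxy)-3,5-dimethylbenzaldehyde oxime | COCOc1c(C)c(OCOC)c(C)c(OCOC)c1/C=N/O | intermediate
10 | (Z)-N-hydroxy-2,4,6-tris(methoxymethoxy)-3,5-dimethylbenzimidoyl chloride | COCOc1c(C)c(OCOC)c(C)c(OCOC)c1/C(Cl)=N/O | intermediate
11 | 2,4,6-tris(methoxymethoxy)-3,5-dimethylbenzonitrile oxide | COCOc1c(C)c(OCOC)c(C)c(OCOC)c1C#[N+][O-] | intermediate
12 | methyl 3,5-dihydroxy-4-methoxybenzoate | COC(=O)c1cc(O)c(OC)c(O)c1 | starting material
13 | methyl 3,5-bis(benzyloxy)-4-methoxybenzoate | COC(=O)c1cc(OCc2ccccc2)c(OC)c(OCc2ccccc2)c1 | intermediate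
14 | 3,5-bis(benzyloxy)-N,4-dimethoxy-N-methylbenzamide | CON(C)C(=O)c1cc(OCc2ccccc2)c(OC)c(OCc2ccccc2)c1 | intermediate
15 | tributyl[(benzyloxy)methyl]stannane | CCCC[Sn](CCCC)(CCCC)COCc1ccccc1 | starting material
16 | (benzyloxy)methyllithium | [Li]COCc1ccccc1 | intermediate
17 | 2-(benzyloxy)-1-[3,5-bis(benzyloxy)-4-methoxyphenyl]ethanone | COc1c(OCc2ccccc2)cc(C(=O)COCc2ccccc2)cc1OCc1ccccc1 | intermediate
18 | 1-{2-(benzyloxy)-1-[3,5-bis(benzyloxy)-4-methoxyphenyl]ethenyl}pyrrolidine (double-bond geometry open, erased in step 10) | COc1c(OCc2ccccc2)cc(C(=COCc2ccccc2)N2CCCC2)cc1OCc1ccccc1 | intermediate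
19 | 4-(benzyloxy)-5-[3,5-bis(benzyloxy)-4-methoxyphenyl]-5-(pyrrolidin-1-yl)-3-[2,4,6-tris(methoxymethoxy)-3,5-dimethylphenyl]-4,5-dihydroisoxazole (racemic, both stereocentres erased in step 10) | COCOc1c(C)c(OCOC)c(C)c(OCOC)c1C1=NOC(N2CCCC2)(c2cc(OCc3ccccc3)c(OC)c(OCc3ccccc3)c2)C1OCc1ccccc1 | intermediate
20 | 4-(benzyloxy)-5-[3,5-bis(benzyloxy)-4-methoxyphenyl]-3-[2,4,6-tris(methoxymethoxy)-3,5-dimethylphenyl]isoxazole | COCOc1c(C)c(OCOC)c(C)c(OCOC)c1-c1noc(-c2cc(OCc3ccccc3)c(OC)c(OCc3ccccc3)c2)c1OCc1ccccc1 | intermediate
21 | (2E)-3-amino-2-(benzyloxy)-1-[3,5-bis(benzyloxy)-4-methoxyphenyl]-3-[2,4,6-tris(methoxymethoxy)-3,5-dimethylphenyl]prop-2-en-1-one | COCOc1c(C)c(OCOC)c(C)c(OCOC)c1/C(N)=C(\OCc1ccccc1)C(=O)c1cc(OCc2ccccc2)c(OC)c(OCc2ccccc2)c1 | intermediate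
22 | 2-(benzyloxy)-1-[3,5-bis(benzyloxy)-4-methoxyphenyl]-3-(2,4,6-trihydroxy-3,5-dimethylphenyl)propane-1,3-dione (racemic, enolisable) | Cc1c(O)c(C)c(O)c(C(=O)C(OCc2ccccc2)C(=O)c2cc(OCc3ccccc3)c(OC)c(OCc3ccccc3)c2)c1O | intermediate
23 | 3-(benzyloxy)-2-[3,5-bis(benzyloxy)-4-methoxyphenyl]-5,7-dihydroxy-6,8-dimethyl-4H-chromen-4-one | COc1c(OCc2ccccc2)cc(-c2oc3c(C)c(O)c(C)c(O)c3c(=O)c2OCc2ccccc2)cc1OCc1ccccc1 | intermediate
24 | 6,8-di-C-methylmyricetin 4'-methyl ether, 2-(3,5-dihydroxy-4-methoxyphenyl)-3,5,7-trihydroxy-6,8-dimethyl-4H-chromen-4-one | COc1c(O)cc(-c2oc3c(C)c(O)c(C)c(O)c3c(=O)c2O)cc1O | target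

Total step count: 13. Longest linear sequence: 10 steps (steps 1–6, then 10–13).

Steps most likely to fail

Risk 1, step 10. Pyrrolidine may leave the cycloadduct too early, while dipole is still present, and capture it. The addition to a crowded, trisubstituted enamine may be slow. Adventitious water may hydrolyse the enamine. The fallback removes the amine from the design and sets out from 17 and 11. Ketone 17 is deprotonated with LiN(SiMe3)2 in THF at −78 °C to the lithium enolate F1, whose hindered silylamine by-product does not add to nitrile oxides. Dipole 11 is then added and the mixture warmed to 0 °C. The known addition of nitrile oxides to ketone enolates (stepwise C-attack, then O-closure) should give the 5-hydroxy-4,5-dihydroisoxazole F2. Catalytic pyridinium p-toluenesulfonate in warm toluene dehydrates it, and the route is rejoined at 20.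

Risk 2, step 11. The reductive ring opening may be slow or incomplete, because the ring nitrogen next to the doubly ortho-substituted aryl group coordinates poorly to molybdenum. The fallback inverts the order of the endgame and sets out from 20. H2 over Pd(OH)2/C in THF/MeOH first strips the three benzyl groups, which uncovers the heterocycle. It then cleaves the N–O bond to give the trihydroxy enaminone F3. Without exposure to air, F3 is heated with aq HCl in MeOH, which removes the MOM groups, hydrolyses the enaminone and closes ring C. The route is rejoined directly at 24, bypassing 21–23.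

Risk 3, step 9. The tin–lithium exchange may be incomplete, butyl transfer from residual n-BuLi may compete, or the α-alkoxy carbanion may rearrange on warming before it is acylated. The tin-free fallback sets out from 13. tert-Butyl benzyloxyacetate is converted with LiN(i-Pr)2 in THF at −78 °C into the lithium ester enolate F4. Used in excess, F4 undergoes a crossed Claisen condensation with ester 13 to give the β-keto ester F5. Trifluoroacetic acid in CH2Cl2 cleaves the tert-butyl ester to the β-keto acid F6, which decarboxylates on warming in toluene. The route is rejoined at 17.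

Further compounds
F1 | step 10 | lithium enolate of 2-(benzyloxy)-1-[3,5-bis(benzyloxy)-4-methoxyphenyl]ethanone | [Li]OC(=COCc1ccccc1)c1cc(OCc2ccccc2)c(OC)c(OCc2ccccc2)c1
F2 | step 10 | 4-(benzyloxy)-5-[3,5-bis(benzyloxy)-4-methoxyphenyl]-3-[2,4,6-tris(methoxymethoxy)-3,5-dimethylphenyl]-4,5-dihydroisoxazol-5-ol (racemic) | COCOc1c(C)c(OCOC)c(C)c(OCOC)c1C1=NOC(O)(c2cc(OCc3ccccc3)c(OC)c(OCc3ccccc3)c2)C1OCc1ccccc1
F3 | step 11 | (2E)-3-amino-1-(3,5-dihydroxy-4-methoxyphenyl)-2-hydroxy-3-[2,4,6-tris(methoxymethoxy)-3,5-dimethylphenyl]prop-2-en-1-one | COCOc1c(C)c(OCOC)c(C)c(OCOC)c1/C(N)=C(\O)C(=O)c1cc(O)c(OC)c(O)c1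
F4 | step 9 | lithium enolate of tert-butyl benzyloxyacetate | [Li]OC(=COCc1ccccc1)OC(C)(C)C
F5 | step 9 | tert-butyl 2-(benzyloxy)-3-[3,5-bis(benzyloxy)-4-methoxyphenyl]-3-oxopropanoate (racemic) | COc1c(OCc2ccccc2)cc(C(=O)C(OCc2ccccc2)C(=O)OC(C)(C)C)cc1OCc1ccccc1
F6 | step 9 | 2-(benzyloxy)-3-[3,5-bis(benzyloxy)-4-methoxyphenyl]-3-oxopropanoic acid (racemic) | COc1c(OCc2ccccc2)cc(C(=O)C(OCc2ccccc2)C(=O)O)cc1OCc1ccccc1
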